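## The problem

The target **21** is a 3,3,5,5-tetrasubstituted 1,2-dioxolane (ring O1–O2–C3–C4–C5) with nothing fused to it. C3 carries CH3 and CH2CO2H. C5 carries CH3 and the chain C6–C17, which has a methyl-bearing stereocentre at C7, E double bonds at C12=C13 and C16=C17, and a phenyl group on C17. The synthesis must therefore create two fully substituted, oxygen-bearing carbons in a 1,3 relation across a peroxide and attach a twelve-carbon chain to one of them. Three stereocentres must be fixed: C3 and C5 (both R in the acid, the two methyl groups cis, so arm and chain lie on the same face) and C7 (R). C7 is separated from C5 by the C6 methylene and its substituents differ only as CH3 against CH2, so it can be bought with citronellal but cannot be expected to steer C5. C3 and C5 can influence each other only in the ring-closing event. Once the ring exists, the O–O bond excludes hydrogenation, dissolving metals, low-valent metal reagents and warm phosphines; the CH2CO2H arm is a β-peroxy carbonyl that can open by β-elimination under base; the styrenyl diene does not tolerate cationic or electrophilic conditions. The feature that allows a convergent ring synthesis is that C4 is a bare CH2 between two methyl-bearing quaternary carbons. C4=C5 with its methyl can be the 2-methylallyl terminus of a citronellal-derived chain, which gives a tertiary cation at C5 when C4 attacks. C3 with its methyl and two-carbon arm is the carbonyl carbon of a masked 4-hydroxybutan-2-one, which can be ionised to a peroxycarbenium ion.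

## Retrosynthesis

**Acid arm (21 ⇒ 20 ⇒ 19 ⇒ 18).** No skeletal bond is cut. The carboxyl carbon is taken back through aldehyde **20** and alcohol **19** to the silyl ether **18**. The neighbouring choice, an ester carried from the start, would put a carbonyl two atoms from the cationic centre of the ring-forming step and would end with a saponification β to the peroxide. The forward steps need only fluoride and two non-reducing oxidations that leave O–O and both alkenes alone.

**C12=C13 (18 ⇒ 17 + 14; 14 ⇒ 13 ⇒ 12).** The chain is cut at the isolated double bond into aldehyde **17** and the tetrazolyl sulfone **14**, which comes in two steps from the purchasable alcohol **12** through sulfide **13**. A cut at the styrenyl C16=C17 would leave an alkene in the ring-forming substrate, and an sp3–sp3 cut at C13–C14 would need organometallic coupling next to a peroxide. The chosen cut removes both alkenes from the cationic step, which matters because the styrene is itself a good π-nucleophile. It also places the only stereoselective olefination between two unbranched partners. The forward reaction must give the E alkene and must not attack O–O.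

**C12 oxidation level (17 ⇒ 16 ⇒ 15).** The aldehyde is traced through alcohol **16** to the benzoate **15**. A benzoate survives SnCl4, is not nucleophilic enough to intercept a cation, and is removed by methanolysis without touching the silyl ether.

**Ring (15 ⇒ 7 + 11).** C3–C4 and O1–C5 are cut together. This gives the 1,1-disubstituted alkene **7**, which holds C4–C12 with C7 in place, and the triethylsilylperoxy ketal **11**, which holds C3, its methyl, the arm and both oxygens. The neighbouring pairing (C4–C5 and O2–C3) would make the alkene partner a β,γ-unsaturated ester and put the intermediate cation next to an ester. Here the π-nucleophile is a plain isobutylene-type alkene and the cation at C5 is flanked only by alkyl groups. The precursors have one stereocentre between them and are joined in a single operation. The forward reaction must deliver regiochemistry (attack through CH2) and chemoselectivity; the relative configuration of C3 and C5 is only weakly biased and the relation to C7 is not controlled, so a separation is built into the plan.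

**Peroxy ketal (11 ⇒ 10 ⇒ 9 ⇒ 8).** The O–Si bond is cut to give hydroperoxide **10**. The C3–OOH and C3–OCH3 bonds are then traced to the C=CH2 of silyl ether **9** (ozonolysis in methanol), made from 3-methylbut-3-en-1-ol **8**. Acid-catalysed peroxyketalisation of the corresponding β-silyloxy ketone with H2O2 would risk β-elimination and gem-dihydroperoxide formation; the ozonolysis is acid-free and gives the mixed methoxy hydroperoxide directly.

**Alkene (7 ⇒ 6 ⇒ 5 ⇒ 3 + 4; 3 ⇒ 2 ⇒ 1).** The C4=C5 methylene is traced to ketone **6** (Wittig). The C10–C11 bond is traced through enone benzoate **5** to a cross-metathesis of ketone **3** with allyl benzoate **4**. The C5 methyl is traced through alcohol **2** to a Grignard addition to (R)-citronellal **1**, which supplies C7. Cleaving the citronellal alkene and rebuilding by olefination would cost three more steps. Hydrogenation is placed before the methylenation and before any peroxide exists.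

## Roads not taken

**Alternative 1:** The cut removes both arm bonds (C3–C2' and C5–C6) from a preformed dioxolane. The partners are the bis-ketal 3,5-dimethoxy-3,5-dimethyl-1,2-dioxolane **A2** and the bis-nucleophile trimethyl{2-[(trimethylsilyl)oxy]prop-2-en-1-yl}silane **A3**. Me3SiOSO2CF3 would ionise the two ketal carbons in turn; the allylsilane terminus of **A3** adds first, and the regenerated silyl enol ether closes onto the second peroxycarbenium ion to give the bridged meso ketone **A1**.
- Merits: the three-carbon bridge can only span one face, so the cis relation of the arms is enforced by construction. This is the one question the chosen plan leaves to a weak steric bias and a separation, and here Alternative 1 is better. The ring also comes from pentane-2,4-dione and H2O2.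
- Weak points: **A1** is meso, so all absolute stereochemistry is still to come. It would need an enantioselective, desymmetrising Baeyer–Villiger oxidation of a peroxide-bridged ketone, which is without precedent on this ring system. After lactone opening, C6 is a hydroxymethyl group on a quaternary peroxide carbon, and the C6–C7 bond and the C7 stereocentre must then be made without hydrogenation or strongly reducing organometallics.
- Comparison: the chosen plan sets against the enforced cis relation a purchased C7 stereocentre, two ring bonds in one known reaction, and far fewer uncertain steps.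

**Alternative 2:** The cut takes both C–O bonds of the ring (O1–C5, O2–C3) back to O2 and the C3–C5 bond of the vinylcyclopropane **A5**. Under (C6H5Se)2, light and O2, a phenylselenyl radical adds to the vinyl group, the ring opens to the tertiary C5 radical, O2 is captured, and the peroxyl radical closes 5-exo onto C3 with loss of the selenyl radical to give the 3-ethenyl dioxolane **A4**.
- Merits: the peroxide comes from O2, no hydroperoxide or ozonide is handled, the medium is neutral, and no carbocation is involved, so proton loss and hydride shifts are not an issue. In this respect it is gentler than the chosen key step.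
- Weak points: **A5**, a cyclopropane with two quaternary carbons and the full chain, is harder to make than **7**, and its stereocentres are erased on ring opening. C5 is set by O2 capture at a planar radical without control by C7, and C3 is set in a cyclisation whose cis preference is uncertain for two quaternary centres. The vinyl group of **A4** must then be turned into CH2CO2H by anti-Markovnikov hydration and two oxidations beside the peroxide.
- Comparison: stereocontrol is no better, the key step forms no C–C bond, and the sequence is longer. The chosen plan is convergent and rests on a closer precedent.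

**Alternative 3:** The cut is C4–C5 and O2–C3, the same annulation with the roles as usually assigned. The silylperoxy ketal of the chain ketone, **A7**, would be ionised by SnCl4 to a peroxycarbenium ion at C5. Methyl 3-methylbut-3-enoate **A8** adds through its CH2, and the cation at C3 is captured by the peroxide oxygen to give the ester **A6**.
- Merits: the arm arrives at the acid oxidation level, so desilylation and two oxidations are replaced by one hydrolysis, about two steps fewer. The purchasable **A8** can be used in excess, as the annulation prefers. On step count this road is better.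
- Weak points: **A8** is a less nucleophilic, inductively deactivated alkene. The cation at C3 sits β to an ester carbonyl and next to an acidic CH2, so proton loss to the conjugated enoate competes with closure. The valuable chain component is the one that is ionised. The last step is a basic hydrolysis β to the peroxide, which can open the ring and scramble C3.
- Comparison: stereocontrol is the same as in the chosen plan. The chosen plan sets against the shorter endgame a better nucleophile, a cation remote from any carbonyl and no late basic step. Because **7** is the direct precursor of **A7**, the role-exchanged variant remains available as a fallback from the same intermediates.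

Key step: step 11

Remark on the chemistry: (R)-citronellal of high enantiomeric purity is assumed, since it alone fixes C7. Compounds **2**, **5**, **10** and **11** are carried as mixtures at centres that are erased or made planar later.

## Route

Step 1
Reactants: 1 (R)-citronellal [(3R)-3,7-dimethyloct-6-enal]
Product: 2 (4R)-4,8-dimethylnon-7-en-2-ol (both C2 epimers)
Conditions: CH3MgBr, THF, 0 °C; aq. NH4Cl
Reagents that add atoms: methylmagnesium bromide, C[Mg]Br
Why: Grignard addition to an aldehyde introduces the future C5 methyl; the new carbinol centre is formed as both epimers and is oxidised in step 2, and C7 (β to the carbonyl) is untouched.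

Step 2
Reactants: 2 (4R)-4,8-dimethylnon-7-en-2-ol
Product: 3 (4R)-4,8-dimethylnon-7-en-2-one
Conditions: (COCl)2, DMSO, CH2Cl2, −78 °C; Et3N, −78 °C to rt
Reagents that add atoms: none
Why: Swern oxidation of a secondary alcohol; the trisubstituted alkene is inert and the only stereocentre is β to the new ketone, so it cannot epimerise.

Step 3
Reactants: 3 (4R)-4,8-dimethylnon-7-en-2-one; 4 allyl benzoate (prop-2-en-1-yl benzoate)
Product: 5 (2E,6R)-6-methyl-8-oxonon-2-en-1-yl benzoate (with some 2Z isomer)
Conditions: 4 (3 equiv), second-generation Hoveyda–Grubbs catalyst RuCl2(H2IMes)(=CH-C6H4-2-OiPr) (5 mol %), CH2Cl2, 40 °C, argon sweep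
Reagents that add atoms: none
Why: Olefin cross-metathesis in which the isopropylidene terminus is exchanged for the CH–CH2OBz unit with loss of 2-methylpropene, an established reaction of prenyl-type alkenes with N-heterocyclic-carbene ruthenium catalysts; the E/Z ratio is irrelevant because the alkene is saturated in step 4.

Step 4
Reactants: 5 (2E,6R)-6-methyl-8-oxonon-2-en-1-yl benzoate
Product: 6 (6R)-6-methyl-8-oxononyl benzoate
Conditions: H2 (1 atm), RhCl(PPh3)3 (5 mol %), toluene–EtOH, rt
Reagents that add atoms: none
Why: Homogeneous hydrogenation of a 1,2-disubstituted alkene with Wilkinson's catalyst, chosen over palladium on carbon to avoid hydrogenolysis of the allylic benzoate; ketone and ester are not reduced.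

Step 5
Reactants: 6 (6R)-6-methyl-8-oxononyl benzoate
Product: 7 (6R)-6,8-dimethylnon-8-en-1-yl benzoate
Conditions: Ph3PCH3Br, KOtBu, THF, 0 °C to rt
Reagents that add atoms: methyltriphenylphosphonium bromide, C[P+](c1ccccc1)(c1ccccc1)c1ccccc1.[Br-]
Why: Wittig methylenation; the unstabilised ylide reacts with the methyl ketone much faster than with the benzoate at 0 °C, and the stereocentre is β to the carbonyl.

Step 6
Reactants: 8 3-methylbut-3-en-1-ol
Product: 9 tert-butyl[(3-methylbut-3-en-1-yl)oxy]diphenylsilane
Conditions: tBuPh2SiCl, imidazole, DMF, rt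
Reagents that add atoms: tert-butyl(chloro)diphenylsilane, CC(C)(C)[Si](Cl)(c1ccccc1)c1ccccc1
Why: Standard silylation of a primary alcohol; the bulky, weakly basic silyl ether is chosen to stay passive toward SnCl4 and toward the cations of step 11.

Step 7
Reactants: 9 tert-butyl[(3-methylbut-3-en-1-yl)oxy]diphenylsilane
Product: 10 4-[(tert-butyldiphenylsilyl)oxy]-2-methoxybutan-2-yl hydroperoxide (racemic)
Conditions: O3, CH2Cl2–MeOH, −78 °C; N2 purge, no reductant
Reagents that add atoms: ozone, [O-][O+]=O; methanol, CO
Why: Ozonolysis in methanol (Criegee mechanism): the primary ozonide of a 1,1-disubstituted alkene fragments to formaldehyde and the more substituted carbonyl oxide, which methanol traps as the α-methoxy hydroperoxide.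

Step 8
Reactants: 10 4-[(tert-butyldiphenylsilyl)oxy]-2-methoxybutan-2-yl hydroperoxide
Product: 11 4-(tert-butyldiphenylsilyloxy)-2-methoxy-2-(triethylsilylperoxy)butane (racemic)
Conditions: Et3SiCl, imidazole, DMF, 0 °C
Reagents that add atoms: chlorotriethylsilane, CC[Si](Cl)(CC)CC
Why: O-silylation of a hydroperoxide; the triethylsilyl group is kept on oxygen long enough for the ring closure of step 11 and is then lost easily.

Step 9
Reactants: 12 (4E)-5-phenylpent-4-en-1-ol
Product: 13 1-phenyl-5-{[(4E)-5-phenylpent-4-en-1-yl]sulfanyl}-1H-tetrazole
Conditions: 1-phenyl-1H-tetrazole-5-thiol, PPh3, DIAD, THF, 0 °C to rt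
Reagents that add atoms: 1-phenyl-1H-tetrazole-5-thiol, Sc1nnnn1-c1ccccc1
Why: Mitsunobu thioetherification of a primary alcohol with an acidic heteroaryl thiol.

Step 10
Reactants: 13 1-phenyl-5-{[(4E)-5-phenylpent-4-en-1-yl]sulfanyl}-1H-tetrazole
Product: 14 1-phenyl-5-{[(4E)-5-phenylpent-4-en-1-yl]sulfonyl}-1H-tetrazole
Conditions: (NH4)6Mo7O24·4H2O (10 mol %), 30 % aq. H2O2, EtOH, 0 °C to rt
Reagents that add atoms: hydrogen peroxide, OO
Why: Molybdate-catalysed oxidation of the sulfide to the sulfone; this oxidant is selective for sulfur and spares the styrene, which a peracid would epoxidise.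

Step 11
Reactants: 7 (6R)-6,8-dimethylnon-8-en-1-yl benzoate; 11 4-(tert-butyldiphenylsilyloxy)-2-methoxy-2-(triethylsilylperoxy)butane
Product: 15 (3S,5R)-3-{2-[(tert-butyldiphenylsilyl)oxy]ethyl}-5-[(2R)-7-(benzoyloxy)-2-methylheptyl]-3,5-dimethyl-1,2-dioxolane (isolated after separation from its three diastereomers)
Conditions: 11 (1.5 equiv), SnCl4 (1.5 equiv), CH2Cl2, −78 °C; aq. NaHCO3; silica gel, then preparative HPLC
Reagents that add atoms: none
Why: SnCl4 abstracts methoxide from 11 to give the peroxycarbenium ion at C3; the CH2 terminus (C4) of the alkene of 7 adds to it (C3–C4) and leaves a tertiary carbocation at C5, which the silylated peroxide oxygen O1 captures (O1–C5) with loss of the triethylsilyl group as Et3SiCl. The closest known reaction type is this same Lewis acid annulation of ketone-derived triethylsilylperoxy ketals with alkenes, 1,1-disubstituted ones included, to give 1,2-dioxolanes. The one ring closes by O–C bond formation in a five-membered closure onto a planar carbocation (formally 5-endo, but without the geometric handicap of endo attack on a π bond, because the electrophilic carbon offers a vacant p orbital). C3 is created in the C–C bond-forming step from a planar cation with no stereocentre within reach, so both configurations form. C5 is created in the closure: relative to C3 it is governed only by the preference of the larger groups (silyloxyethyl at C3, branched chain at C5) for pseudo-equatorial positions in an envelope-like transition state, which should favour the arm/chain-cis (methyl/methyl-cis) pair that the target needs, but only weakly; relative to C7 it is not controlled. Four diastereomers are therefore expected, the two 3,5-cis ones in similar amounts; 15 has to be separated, its cis relation is to be checked by NOE between the ring methyl groups, and the C5/C7 relation is to be confirmed on the final acid. The selectivities the step does need are regio- and chemoselectivity: attack through CH2 is secured by the tertiary cation it produces, the 1,1-disubstituted alkene is the only π-nucleophile because the chain ends in a benzoate and not in the diene, and the silyl ether and benzoate are too weakly nucleophilic to intercept the cations at −78 °C.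

Step 12
Reactants: 15 (3S,5R)-3-{2-[(tert-butyldiphenylsilyl)oxy]ethyl}-5-[(2R)-7-(benzoyloxy)-2-methylheptyl]-3,5-dimethyl-1,2-dioxolane
Product: 16 (3S,5R)-3-{2-[(tert-butyldiphenylsilyl)oxy]ethyl}-5-[(2R)-7-hydroxy-2-methylheptyl]-3,5-dimethyl-1,2-dioxolane
Conditions: K2CO3, MeOH, rt
Reagents that add atoms: none
Why: Base-catalysed transesterification of the benzoate; the peroxide carbons carry no hydrogen, so base-induced Kornblum–DeLaMare fragmentation is impossible, and the silyl ether is stable to carbonate in methanol.

Step 13
Reactants: 16 (3S,5R)-3-{2-[(tert-butyldiphenylsilyl)oxy]ethyl}-5-[(2R)-7-hydroxy-2-methylheptyl]-3,5-dimethyl-1,2-dioxolane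
Product: 17 (3S,5R)-3-{2-[(tert-butyldiphenylsilyl)oxy]ethyl}-3,5-dimethyl-5-[(2R)-2-methyl-7-oxoheptyl]-1,2-dioxolane
Conditions: Dess–Martin periodinane, NaHCO3, CH2Cl2, 0 °C to rt
Reagents that add atoms: none
Why: Dess–Martin oxidation of a primary alcohol to the aldehyde under near-neutral, non-reducing conditions that leave the O–O bond alone.

Step 14
Reactants: 17 (3S,5R)-3-{2-[(tert-butyldiphenylsilyl)oxy]ethyl}-3,5-dimethyl-5-[(2R)-2-methyl-7-oxoheptyl]-1,2-dioxolane; 14 1-phenyl-5-{[(4E)-5-phenylpent-4-en-1-yl]sulfonyl}-1H-tetrazole
Product: 18 (3S,5R)-3-{2-[(tert-butyldiphenylsilyl)oxy]ethyl}-3,5-dimethyl-5-[(2R,7E,11E)-2-methyl-12-phenyldodeca-7,11-dien-1-yl]-1,2-dioxolane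
Conditions: 14, KN(SiMe3)2, DME, −60 °C; then 17, −60 °C to rt
Reagents that add atoms: none
Why: Julia–Kocienski olefination; premetalated 1-phenyltetrazolyl sulfones with a potassium counter-ion in DME should give the E alkene from unbranched partners through anti addition, Smiles rearrangement and anti elimination, and the hindered tertiary dialkyl peroxide offers the carbanion no acidic hydrogen and a poorly accessible O–O bond at low temperature.

Step 15
Reactants: 18 (3S,5R)-3-{2-[(tert-butyldiphenylsilyl)oxy]ethyl}-3,5-dimethyl-5-[(2R,7E,11E)-2-methyl-12-phenyldodeca-7,11-dien-1-yl]-1,2-dioxolane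
Product: 19 2-{(3S,5R)-3,5-dimethyl-5-[(2R,7E,11E)-2-methyl-12-phenyldodeca-7,11-dien-1-yl]-1,2-dioxolan-3-yl}ethan-1-ol
Conditions: Bu4NF, THF, 0 °C to rt
Reagents that add atoms: none
Why: Fluoride cleavage of the silyl ether; nothing else in 18 responds to fluoride, and the peroxide is inert to it.

Step 16
Reactants: 19 2-{(3S,5R)-3,5-dimethyl-5-[(2R,7E,11E)-2-methyl-12-phenyldodeca-7,11-dien-1-yl]-1,2-dioxolan-3-yl}ethan-1-ol
Product: 20 {(3R,5R)-3,5-dimethyl-5-[(2R,7E,11E)-2-methyl-12-phenyldodeca-7,11-dien-1-yl]-1,2-dioxolan-3-yl}acetaldehyde
Conditions: Dess–Martin periodinane, NaHCO3, CH2Cl2, 0 °C; used at once without chromatography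
Reagents that add atoms: none
Why: Dess–Martin oxidation under bicarbonate buffer keeps the β-peroxy aldehyde away from the bases that would open the ring by β-elimination; C3 is quaternary and cannot epimerise (its descriptor changes to R only through the priorities).

Step 17
Reactants: 20 {(3R,5R)-3,5-dimethyl-5-[(2R,7E,11E)-2-methyl-12-phenyldodeca-7,11-dien-1-yl]-1,2-dioxolan-3-yl}acetaldehyde
Product: 21 {(3R,5R)-3,5-dimethyl-5-[(2R,7E,11E)-2-methyl-12-phenyldodeca-7,11-dien-1-yl]-1,2-dioxolan-3-yl}acetic acid (target)
Conditions: NaClO2, NaH2PO4, 2-methylbut-2-ene (excess), tBuOH–H2O, 0 °C to rt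
Reagents that add atoms: sodium chlorite, [Na+].[O-]Cl=O
Why: Pinnick oxidation of the aldehyde to the acid in a weakly acidic buffer; excess 2-methylbut-2-ene scavenges the hypochlorous acid and so protects both chain alkenes, and a dialkyl peroxide is stable to chlorite.

## Compound list

1 | (R)-citronellal, (3R)-3,7-dimethyloct-6-enal | C[C@H](CCC=C(C)C)CC=O | starting material
2 | (4R)-4,8-dimethylnon-7-en-2-ol (C2 epimers) | C[C@H](CCC=C(C)C)CC(C)O | intermediate
3 | (4R)-4,8-dimethylnon-7-en-2-one | C[C@H](CCC=C(C)C)CC(C)=O | intermediate
4 | allyl benzoate | C=CCOC(=O)c1ccccc1 | starting material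
5 | (2E,6R)-6-methyl-8-oxonon-2-en-1-yl benzoate | C[C@H](CC/C=C/COC(=O)c1ccccc1)CC(C)=O | intermediate
6 | (6R)-6-methyl-8-oxononyl benzoate | C[C@H](CCCCCOC(=O)c1ccccc1)CC(C)=O | intermediate
7 | (6R)-6,8-dimethylnon-8-en-1-yl benzoate | C=C(C)C[C@H](C)CCCCCOC(=O)c1ccccc1 | intermediate
8 | 3-methylbut-3-en-1-ol | C=C(C)CCO | starting material
9 | tert-butyl[(3-methylbut-3-en-1-yl)oxy]diphenylsilane | C=C(C)CCO[Si](c1ccccc1)(c1ccccc1)C(C)(C)C | intermediate
10 | 4-[(tert-butyldiphenylsilyl)oxy]-2-methoxybutan-2-yl hydroperoxide (racemic) | COC(C)(CCO[Si](c1ccccc1)(c1ccccc1)C(C)(C)C)OO | intermediate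
11 | 4-(tert-butyldiphenylsilyloxy)-2-methoxy-2-(triethylsilylperoxy)butane (racemic) | COC(C)(CCO[Si](c1ccccc1)(c1ccccc1)C(C)(C)C)OO[Si](CC)(CC)CC | intermediate
12 | (4E)-5-phenylpent-4-en-1-ol | OCCC/C=C/c1ccccc1 | starting material
13 | 1-phenyl-5-{[(4E)-5-phenylpent-4-en-1-yl]sulfanyl}-1H-tetrazole | S(CCC/C=C/c1ccccc1)c1nnnn1-c1ccccc1 | intermediate
14 | 1-phenyl-5-{[(4E)-5-phenylpent-4-en-1-yl]sulfonyl}-1H-tetrazole | O=S(=O)(CCC/C=C/c1ccccc1)c1nnnn1-c1ccccc1 | intermediate
15 | (3S,5R)-3-{2-[(tert-butyldiphenylsilyl)oxy]ethyl}-5-[(2R)-7-(benzoyloxy)-2-methylheptyl]-3,5-dimethyl-1,2-dioxolane | C[C@H](CCCCCOC(=O)c1ccccc1)C[C@]1(C)C[C@](C)(CCO[Si](c2ccccc2)(c2ccccc2)C(C)(C)C)OO1 | intermediate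
16 | (3S,5R)-3-{2-[(tert-butyldiphenylsilyl)oxy]ethyl}-5-[(2R)-7-hydroxy-2-methylheptyl]-3,5-dimethyl-1,2-dioxolane | C[C@H](CCCCCO)C[C@]1(C)C[C@](C)(CCO[Si](c2ccccc2)(c2ccccc2)C(C)(C)C)OO1 | intermediate
17 | (3S,5R)-3-{2-[(tert-butyldiphenylsilyl)oxy]ethyl}-3,5-dimethyl-5-[(2R)-2-methyl-7-oxoheptyl]-1,2-dioxolane | C[C@H](CCCCC=O)C[C@]1(C)C[C@](C)(CCO[Si](c2ccccc2)(c2ccccc2)C(C)(C)C)OO1 | intermediate
18 | (3S,5R)-3-{2-[(tert-butyldiphenylsilyl)oxy]ethyl}-3,5-dimethyl-5-[(2R,7E,11E)-2-methyl-12-phenyldodeca-7,11-dien-1-yl]-1,2-dioxolane | C[C@H](CCCC/C=C/CC/C=C/c1ccccc1)C[C@]1(C)C[C@](C)(CCO[Si](c2ccccc2)(c2ccccc2)C(C)(C)C)OO1 | intermediate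
19 | 2-{(3S,5R)-3,5-dimethyl-5-[(2R,7E,11E)-2-methyl-12-phenyldodeca-7,11-dien-1-yl]-1,2-dioxolan-3-yl}ethan-1-ol | C[C@H](CCCC/C=C/CC/C=C/c1ccccc1)C[C@]1(C)C[C@](C)(CCO)OO1 | intermediate
20 | {(3R,5R)-3,5-dimethyl-5-[(2R,7E,11E)-2-methyl-12-phenyldodeca-7,11-dien-1-yl]-1,2-dioxolan-3-yl}acetaldehyde | C[C@H](CCCC/C=C/CC/C=C/c1ccccc1)C[C@]1(C)C[C@](C)(CC=O)OO1 | intermediate
21 | {(3R,5R)-3,5-dimethyl-5-[(2R,7E,11E)-2-methyl-12-phenyldodeca-7,11-dien-1-yl]-1,2-dioxolan-3-yl}acetic acid | C[C@H](CCCC/C=C/CC/C=C/c1ccccc1)C[C@]1(C)C[C@](C)(CC(=O)O)OO1 | target

## Step count and risk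

Total: 17 steps. Longest linear sequence: 12 steps (steps 1–5 and 11–17, from **1** to **21**). The side branches are steps 6–8 (to **11**) and steps 9–10 (to **14**).

**Step 11 (key step).**
- What may go wrong: poor facial selectivity in the capture of the C5 cation, with no control from C7 and only a weak bias from C3. The wanted isomer is then one of four, and its separation from the other 3,5-cis isomer is laborious. The C5 cation may also be diverted by proton loss or chloride capture before the five-membered closure, and it has the tertiary C7–H in a 1,3 relation.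
- Fallback: exchange the roles of the partners. It sets out from **7** and **9** and returns at **15**. Ozonolysis of **7** in methanol should give (6R)-8-hydroperoxy-8-methoxy-6-methylnonyl benzoate F1. Silylation with Et3SiCl and imidazole gives (6R)-8-methoxy-6-methyl-8-[(triethylsilyl)peroxy]nonyl benzoate F2 (the same compound as A7). SnCl4-mediated annulation of F2 with the 1,1-disubstituted alkene **9**, now used in large excess as this annulation prefers, forms C4–C5 and O2–C3 and leads to **15**.
- What the fallback does and does not cure: the cation to be captured is then at C3, away from the C7–H, and the diastereomer distribution is independent of the first. It creates no control by C7. In either variant, separation of the two cis isomers can be deferred to alcohol **16** if **15** does not resolve.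

**Step 3 (cross-metathesis).**
- What may go wrong: slow turnover at the trisubstituted alkene while self-metathesis of **4** consumes the catalyst, giving incomplete conversion.
- Fallback: build C11–C12 by olefination. It sets out from **3** and returns at **7**. Ozonolysis of **3** with Me2S work-up gives (4R)-4-methyl-6-oxoheptanal F3. Aldehyde-selective Horner–Wadsworth–Emmons reaction with triethyl phosphonoacetate (LiCl, DBU) gives ethyl (2E,6R)-6-methyl-8-oxonon-2-enoate F4. Hydrogenation over Pd/C gives ethyl (6R)-6-methyl-8-oxononanoate F5. Wittig methylenation gives ethyl (6R)-6,8-dimethylnon-8-enoate F6. Reduction with LiAlH4 gives (6R)-6,8-dimethylnon-8-en-1-ol F7, and benzoylation (BzCl, pyridine) gives **7**.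

**Step 14 (Julia–Kocienski olefination).**
- What may go wrong: erosion of E selectivity at C12=C13, with a Z isomer that is hard to remove from a hydrocarbon-like product, or consumption of the metalated sulfone by the peroxide.
- Fallback: reverse the polarity of the coupling. It sets out from **16** (and from **12** for the aldehyde partner) and returns at **18**. Mesylation of **16** gives (3S,5R)-3-{2-[(tert-butyldiphenylsilyl)oxy]ethyl}-5-[(2R)-7-(methanesulfonyloxy)-2-methylheptyl]-3,5-dimethyl-1,2-dioxolane F8. Phosphine-free displacement with sodium 1-phenyl-1H-tetrazole-5-thiolate gives (3S,5R)-3-{2-[(tert-butyldiphenylsilyl)oxy]ethyl}-3,5-dimethyl-5-{(2R)-2-methyl-7-[(1-phenyl-1H-tetrazol-5-yl)sulfanyl]heptyl}-1,2-dioxolane F9. Molybdate/H2O2 oxidation gives (3S,5R)-3-{2-[(tert-butyldiphenylsilyl)oxy]ethyl}-3,5-dimethyl-5-{(2R)-2-methyl-7-[(1-phenyl-1H-tetrazol-5-yl)sulfonyl]heptyl}-1,2-dioxolane F10. Olefination of F10 with (4E)-5-phenylpent-4-enal F11 (from **12** by Dess–Martin oxidation), which can be used in excess, gives **18**.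

**Steps 16 and 17 (acid arm).**
- What may go wrong: β-elimination of the peroxide from the β-peroxy aldehyde **20** (ring opening) while it is handled between the two oxidations.
- Fallback: a single-operation oxidation. It sets out from **19** and returns at **21**. Catalytic TEMPO with PhI(OAc)2 in aqueous acetonitrile oxidises the aldehyde further as its hydrate as soon as it forms, so it is never isolated. No new compound is made on this way (entry F0 below).

## Further compounds

F1 | step 11 | (6R)-8-hydroperoxy-8-methoxy-6-methylnonyl benzoate | COC(C)(C[C@H](C)CCCCCOC(=O)c1ccccc1)OO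
F2 | step 11 | (6R)-8-methoxy-6-methyl-8-[(triethylsilyl)peroxy]nonyl benzoate | COC(C)(C[C@H](C)CCCCCOC(=O)c1ccccc1)OO[Si](CC)(CC)CC
F3 | step 3 | (4R)-4-methyl-6-oxoheptanal | C[C@H](CCC=O)CC(C)=O
F4 | step 3 | ethyl (2E,6R)-6-methyl-8-oxonon-2-enoate | C[C@H](CC/C=C/C(=O)OCC)CC(C)=O
F5 | step 3 | ethyl (6R)-6-methyl-8-oxononanoate | C[C@H](CCCCC(=O)OCC)CC(C)=O
F6 | step 3 | ethyl (6R)-6,8-dimethylnon-8-enoate | C[C@H](CCCCC(=O)OCC)CC(C)=C
F7 | step 3 | (6R)-6,8-dimethylnon-8-en-1-ol | C[C@H](CCCCCO)CC(C)=C
F8 | step 14 | (3S,5R)-3-{2-[(tert-butyldiphenylsilyl)oxy]ethyl}-5-[(2R)-7-(methanesulfonyloxy)-2-methylheptyl]-3,5-dimethyl-1,2-dioxolane | C[C@H](CCCCCOS(C)(=O)=O)C[C@]1(C)C[C@](C)(CCO[Si](c2ccccc2)(c2ccccc2)C(C)(C)C)OO1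
F9 | step 14 | (3S,5R)-3-{2-[(tert-butyldiphenylsilyl)oxy]ethyl}-3,5-dimethyl-5-{(2R)-2-methyl-7-[(1-phenyl-1H-tetrazol-5-yl)sulfanyl]heptyl}-1,2-dioxolane | C[C@H](CCCCCSc1nnnn1-c1ccccc1)C[C@]1(C)C[C@](C)(CCO[Si](c2ccccc2)(c2ccccc2)C(C)(C)C)OO1
F10 | step 14 | (3S,5R)-3-{2-[(tert-butyldiphenylsilyl)oxy]ethyl}-3,5-dimethyl-5-{(2R)-2-methyl-7-[(1-phenyl-1H-tetrazol-5-yl)sulfonyl]heptyl}-1,2-dioxolane | C[C@H](CCCCCS(=O)(=O)c1nnnn1-c1ccccc1)C[C@]1(C)C[C@](C)(CCO[Si](c2ccccc2)(c2ccccc2)C(C)(C)C)OO1
F11 | step 14 | (4E)-5-phenylpent-4-enal | O=CCC/C=C/c1ccccc1
F0 | step 16 | none | none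
A1 | alternative 1 | (1R,5S)-1,5-dimethyl-6,7-dioxabicyclo[3.2.1]octan-3-one (meso) | O=C1C[C@]2(C)C[C@](C)(C1)OO2
A2 | alternative 1 | 3,5-dimethoxy-3,5-dimethyl-1,2-dioxolane | COC1(C)CC(C)(OC)OO1
A3 | alternative 1 | trimethyl{2-[(trimethylsilyl)oxy]prop-2-en-1-yl}silane | C=C(C[Si](C)(C)C)O[Si](C)(C)C
A4 | alternative 2 | (3R,5R)-3-ethenyl-3,5-dimethyl-5-[(2R)-7-(tert-butyldiphenylsilyloxy)-2-methylheptyl]-1,2-dioxolane | C[C@H](CCCCCO[Si](c1ccccc1)(c2ccccc2)C(C)(C)C)C[C@]3(C)C[C@](C)(C=C)OO3
A5 | alternative 2 | tert-butyl{[(6R)-7-(2-ethenyl-1,2-dimethylcyclopropyl)-6-methylheptyl]oxy}diphenylsilane (cyclopropane stereoisomers) | C[C@H](CCCCCO[Si](c1ccccc1)(c1ccccc1)C(C)(C)C)CC1(C)CC1(C)C=C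
A6 | alternative 3 | methyl 2-[(3R,5R)-5-[(2R)-7-(benzoyloxy)-2-methylheptyl]-3,5-dimethyl-1,2-dioxolan-3-yl]acetate | C[C@H](CCCCCOC(=O)c1ccccc1)C[C@]1(C)C[C@](C)(CC(=O)OC)OO1
A7 | alternative 3 | (6R)-8-methoxy-6-methyl-8-[(triethylsilyl)peroxy]nonyl benzoate | COC(C)(C[C@H](C)CCCCCOC(=O)c1ccccc1)OO[Si](CC)(CC)CC
A8 | alternative 3 | methyl 3-methylbut-3-enoate | C=C(C)CC(=O)OC
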